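The route rests on cutting the γ-lactone (oxolan-2-one) ring between C4, its CH2, and C5, its O-bearing carbon. The ring oxygen O1 on C5 is used as an enol ether oxygen: in the acyclic precursor, an (E)-β-alkoxy enone made from but-3-yn-2-one, C5 is the electron-poor β-carbon. A primary radical at C4, from (S)-3-bromo-2-methylpropan-1-ol, which supplies C2, C3 with its methyl stereocentre and C4, closes the O1–C2–C3–C4–C5 ring 5-exo and sets C5 trans to the C3 methyl in one operation. Ether-to-lactone oxidation, Wittig extension, Sharpless epoxidation and Mitsunobu coupling with 7-hydroxy-8-methoxycoumarin finish the target.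

Key step: step 2

Remark: lactone atoms are numbered O1, C2 (C=O), C3 (CHMe), C4 (CH2), C5 (CH–O); (S)-3-bromo-2-methylpropan-1-ol, but-3-yn-2-one, the tert-butyl ylide and 7-hydroxy-8-methoxycoumarin are taken as catalogue compounds.

Step 1
Reactants: 1 (2S)-3-bromo-2-methylpropan-1-ol; 2 but-3-yn-2-one
Product: 3 (3E)-4-{[(2S)-3-bromo-2-methylpropyl]oxy}but-3-en-2-one
Conditions: N-methylmorpholine (cat.), CH2Cl2, 0 °C to rt
Reagents that add atoms: none
Why: Amine-catalysed oxa-Michael addition of the primary alcohol to the ynone should give the (E)-β-alkoxy enone without touching the C3 stereocentre, and no new stereocentre is formed.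

Step 2
Reactants: 3 (3E)-4-{[(2S)-3-bromo-2-methylpropyl]oxy}but-3-en-2-one
Product: 4 1-[(2S,4R)-4-methyloxolan-2-yl]propan-2-one
Conditions: Bu3SnH (syringe pump), Et3B/air, PhMe (0.01 M), 0 °C
Reagents that add atoms: none
Why: Bu3Sn• abstracts bromine from 3, and the primary radical at the future ring CH2 (C4) adds to the oxygen-bearing alkene carbon (future C5) of the vinylogous ester, a polarity-matched attack of a nucleophilic alkyl radical on an electron-poor β-carbon, after which the α-keto radical is reduced by Bu3SnH. The closest known reaction type is the radical cyclisation of β-alkoxyacrylates and β-alkoxyvinyl ketones to 2-(acylmethyl)oxolanes and oxanes. The oxolane ring (O1, C2, C3, C4, C5 of the later lactone) is closed in the 5-exo-trig mode by the C4–C5 bond. The new stereocentre C5 is controlled by the C3 methyl group from the chiral pool: in the chair-like transition state the methyl sits pseudo-equatorial, which should place the acylmethyl chain trans to it (2S,4R). The step needs cyclisation to outrun direct reduction (secured by the activated acceptor, high dilution and slow hydride addition), 5-exo over 6-endo closure (secured by the polarisation of the enone) and trans over cis closure (secured by the C3 methyl and the low temperature).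

Step 3
Reactants: 4 1-[(2S,4R)-4-methyloxolan-2-yl]propan-2-one
Product: 6 (3R,5S)-3-methyl-5-(2-oxopropyl)oxolan-2-one, via lactol 5 (not isolated)
Conditions: RuCl3·xH2O (cat.), NaIO4, CCl4/MeCN/H2O, rt
Reagents that add atoms: sodium periodate, [Na+].[O-]I(=O)(=O)=O
Why: RuO4-catalysed ether-to-lactone oxidation should take place at the unhindered α-methylene of the oxolane (C2 of the lactone) in preference to the α-methine that carries the electron-poor acylmethyl chain, through the lactol, and leaves both stereocentres untouched.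

Step 4
Reactants: 6 (3R,5S)-3-methyl-5-(2-oxopropyl)oxolan-2-one; 7 tert-butyl 2-(triphenyl-λ5-phosphanylidene)acetate
Product: 8 tert-butyl (2E)-3-methyl-4-[(2S,4R)-4-methyl-5-oxooxolan-2-yl]but-2-enoate
Conditions: PhCO2H (cat.), PhMe, 110 °C
Reagents that add atoms: none
Why: Wittig olefination with a stabilised ylide runs under neutral conditions, which avoids β-elimination of the ring carboxylate from the β-acyloxy ketone, and should favour the (E)-enoate, the (Z)-isomer being removed by chromatography; no stereocentre is formed.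

Step 5
Reactants: 8 tert-butyl (2E)-3-methyl-4-[(2S,4R)-4-methyl-5-oxooxolan-2-yl]but-2-enoate
Product: 9 (2E)-3-methyl-4-[(2S,4R)-4-methyl-5-oxooxolan-2-yl]but-2-enoic acid
Conditions: TFA, CH2Cl2, 0 °C to rt
Reagents that add atoms: none
Why: Acidolysis of the tert-butyl ester (E1 loss of isobutene) should free the enoic acid while the γ-lactone and the alkene geometry are stable to TFA.

Step 6
Reactants: 9 (2E)-3-methyl-4-[(2S,4R)-4-methyl-5-oxooxolan-2-yl]but-2-enoic acid
Product: 12 (3R,5S)-5-[(2E)-4-hydroxy-2-methylbut-2-en-1-yl]-3-methyloxolan-2-one, via mixed carbonic anhydride 10 (not isolated), via enal 11 (not isolated)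
Conditions: i-BuOCOCl, N-methylmorpholine, THF, −15 °C; then NaBH4, H2O, 0 °C
Reagents that add atoms: none
Why: Mixed-anhydride activation followed by NaBH4 reduction should reduce only the activated acyl group (1,2-reduction through the enal) and leave the γ-lactone, which is inert to NaBH4 at 0 °C; no stereocentre is formed.

Step 7
Reactants: 12 (3R,5S)-5-[(2E)-4-hydroxy-2-methylbut-2-en-1-yl]-3-methyloxolan-2-one
Product: 13 (3R,5S)-5-{[(2R,3R)-3-(hydroxymethyl)-2-methyloxiran-2-yl]methyl}-3-methyloxolan-2-one
Conditions: Ti(OiPr)4 (cat.), D-(−)-diethyl tartrate, t-BuOOH, 4 Å MS, CH2Cl2, −20 °C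
Reagents that add atoms: tert-butyl hydroperoxide, CC(C)(C)OO
Why: Sharpless asymmetric epoxidation of the (E)-allylic alcohol: the titanium D-(−)-tartrate complex delivers oxygen to the alkene face that gives the (2R,3R)-epoxide, a reagent-controlled choice that the remote lactone stereocentres should not override.

Step 8
Reactants: 13 (3R,5S)-5-{[(2R,3R)-3-(hydroxymethyl)-2-methyloxiran-2-yl]methyl}-3-methyloxolan-2-one; 14 7-hydroxy-8-methoxy-2H-chromen-2-one
Product: 15 8-methoxy-7-{[(2R,3R)-3-methyl-3-{[(2S,4R)-4-methyl-5-oxooxolan-2-yl]methyl}oxiran-2-yl]methoxy}-2H-chromen-2-one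
Conditions: PPh3, DIAD, THF, 0 °C to rt
Reagents that add atoms: none
Why: Mitsunobu etherification: the acidic phenol displaces the activated primary hydroxyl by SN2 at CH2, so that no stereocentre is involved and epoxide and lactone should remain intact.

Compound list
1 | (2S)-3-bromo-2-methylpropan-1-ol | BrC[C@@H](C)CO | starting material
2 | but-3-yn-2-one | CC(=O)C#C | starting material
3 | (3E)-4-{[(2S)-3-bromo-2-methylpropyl]oxy}but-3-en-2-one | BrC[C@@H](C)CO/C=C/C(C)=O | intermediate
4 | 1-[(2S,4R)-4-methyloxolan-2-yl]propan-2-one | CC(=O)C[C@@H]1C[C@@H](C)CO1 | intermediate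
5 | 1-[(2S,4R)-5-hydroxy-4-methyloxolan-2-yl]propan-2-one (lactol, both anomers) | CC(=O)C[C@@H]1C[C@@H](C)C(O)O1 | intermediate
6 | (3R,5S)-3-methyl-5-(2-oxopropyl)oxolan-2-one | CC(=O)C[C@@H]1C[C@@H](C)C(=O)O1 | intermediate
7 | tert-butyl 2-(triphenyl-λ5-phosphanylidene)acetate | CC(C)(C)OC(=O)C=P(c1ccccc1)(c1ccccc1)c1ccccc1 | starting material
8 | tert-butyl (2E)-3-methyl-4-[(2S,4R)-4-methyl-5-oxooxolan-2-yl]but-2-enoate | C/C(=C\C(=O)OC(C)(C)C)C[C@@H]1C[C@@H](C)C(=O)O1 | intermediate
9 | (2E)-3-methyl-4-[(2S,4R)-4-methyl-5-oxooxolan-2-yl]but-2-enoic acid | C/C(=C\C(=O)O)C[C@@H]1C[C@@H](C)C(=O)O1 | intermediate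
10 | (2E)-3-methyl-4-[(2S,4R)-4-methyl-5-oxooxolan-2-yl]but-2-enoic 2-methylpropyl carbonic anhydride | C/C(=C\C(=O)OC(=O)OCC(C)C)C[C@@H]1C[C@@H](C)C(=O)O1 | intermediate
11 | (2E)-3-methyl-4-[(2S,4R)-4-methyl-5-oxooxolan-2-yl]but-2-enal | C/C(=C\C=O)C[C@@H]1C[C@@H](C)C(=O)O1 | intermediate
12 | (3R,5S)-5-[(2E)-4-hydroxy-2-methylbut-2-en-1-yl]-3-methyloxolan-2-one | C/C(=C\CO)C[C@@H]1C[C@@H](C)C(=O)O1 | intermediate
13 | (3R,5S)-5-{[(2R,3R)-3-(hydroxymethyl)-2-methyloxiran-2-yl]methyl}-3-methyloxolan-2-one | OC[C@H]1O[C@]1(C)C[C@@H]2C[C@@H](C)C(=O)O2 | intermediate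
14 | 7-hydroxy-8-methoxy-2H-chromen-2-one | COc1c(O)ccc2ccc(=O)oc12 | starting material
15 | 8-methoxy-7-{[(2R,3R)-3-methyl-3-{[(2S,4R)-4-methyl-5-oxooxolan-2-yl]methyl}oxiran-2-yl]methoxy}-2H-chromen-2-one | COc1c(OC[C@H]2O[C@]2(C)C[C@@H]2C[C@@H](C)C(=O)O2)ccc2ccc(=O)oc12 | target

Total step count: 8. Longest linear sequence: 8 steps (1 to 15).

Steps most likely to fail

Step 2. The acyclic 1,3-induction from the C3 methyl may give poor facial selectivity in the 5-exo closure, so that the epimer at the new centre accumulates. The fallback replaces kinetic control by thermodynamic recycling; it sets out from 3 and returns at 4. The cyclisation mixture from 3 is separated, and the unwanted epimer 1-[(2R,4R)-4-methyloxolan-2-yl]propan-2-one F1 is treated with catalytic KOt-Bu in THF. Reversible retro-oxa-Michael opening to (3E,6R)-7-hydroxy-6-methylhept-3-en-2-one F2 and re-closure should equilibrate the two epimers without touching the methyl-bearing centre. Repeated separation and re-equilibration should funnel the material into 4.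

Step 4. Addition of the stabilised ylide to the enolisable methyl ketone may be sluggish and give poor E/Z selectivity, and forcing conditions may trigger β-elimination of the ring carboxylate. The fallback moves the olefination in front of the ether oxidation, where the ring oxygen is a poor leaving group, and uses the epoxide as protection of the alkene; it sets out from 4 and returns at 13. Horner–Wadsworth–Emmons reaction of 4 (triethyl phosphonoacetate, NaH, THF) should give ethyl (2E)-3-methyl-4-[(2S,4R)-4-methyloxolan-2-yl]but-2-enoate F3. Reduction with i-Bu2AlH should give (2E)-3-methyl-4-[(2S,4R)-4-methyloxolan-2-yl]but-2-en-1-ol F4. Sharpless epoxidation under the conditions of step 7 should give [(2R,3R)-3-methyl-3-{[(2S,4R)-4-methyloxolan-2-yl]methyl}oxiran-2-yl]methanol F5. Acetylation (Ac2O, pyridine) should give [(2R,3R)-3-methyl-3-{[(2S,4R)-4-methyloxolan-2-yl]methyl}oxiran-2-yl]methyl acetate F6. RuO4 oxidation in a pH 7 buffered medium (RuCl3·xH2O cat., NaIO4) should give [(2R,3R)-3-methyl-3-{[(2S,4R)-4-methyl-5-oxooxolan-2-yl]methyl}oxiran-2-yl]methyl acetate F7. Methanolysis of the acetate (K2CO3, MeOH, 0 °C) should then deliver 13.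

Step 3. Oxidation may also occur at the ring methine next to the acylmethyl chain, with ring cleavage or over-oxidation. The fallback closes the same C4–C5 bond with C2 already at the acid oxidation level, so that no ether oxidation is needed; it sets out from 1 and returns at 6. Jones oxidation of 1 (CrO3, H2SO4, acetone) should give (2S)-3-bromo-2-methylpropanoic acid F8. N-Methylmorpholine-mediated conjugate addition of F8 to 2 should give (1E)-3-oxobut-1-en-1-yl (2S)-3-bromo-2-methylpropanoate F9. Radical 5-exo cyclisation (Bu3SnH, AIBN, PhH, 80 °C, high dilution) should give 6 directly. This ester-tethered closure has less direct precedent than step 2; its support is the known addition of alkyl radicals to the oxygen-bearing carbon of β-acyloxy acrylates and the known ester-tethered 5-exo radical lactonisations, which need heat to populate the reactive ester rotamer.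

Further compounds
F1 | step 2 | 1-[(2R,4R)-4-methyloxolan-2-yl]propan-2-one | CC(=O)C[C@H]1C[C@@H](C)CO1
F2 | step 2 | (3E,6R)-7-hydroxy-6-methylhept-3-en-2-one | CC(=O)/C=C/C[C@@H](C)CO
F3 | step 4 | ethyl (2E)-3-methyl-4-[(2S,4R)-4-methyloxolan-2-yl]but-2-enoate | CCOC(=O)/C=C(\C)C[C@@H]1C[C@@H](C)CO1
F4 | step 4 | (2E)-3-methyl-4-[(2S,4R)-4-methyloxolan-2-yl]but-2-en-1-ol | OC/C=C(\C)C[C@@H]1C[C@@H](C)CO1
F5 | step 4 | [(2R,3R)-3-methyl-3-{[(2S,4R)-4-methyloxolan-2-yl]methyl}oxiran-2-yl]methanol | OC[C@H]1O[C@]1(C)C[C@@H]2C[C@@H](C)CO2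
F6 | step 4 | [(2R,3R)-3-methyl-3-{[(2S,4R)-4-methyloxolan-2-yl]methyl}oxiran-2-yl]methyl acetate | CC(=O)OC[C@H]1O[C@]1(C)C[C@@H]2C[C@@H](C)CO2
F7 | step 4 | [(2R,3R)-3-methyl-3-{[(2S,4R)-4-methyl-5-oxooxolan-2-yl]methyl}oxiran-2-yl]methyl acetate | CC(=O)OC[C@H]1O[C@]1(C)C[C@@H]2C[C@@H](C)C(=O)O2
F8 | step 3 | (2S)-3-bromo-2-methylpropanoic acid | BrC[C@@H](C)C(=O)O
F9 | step 3 | (1E)-3-oxobut-1-en-1-yl (2S)-3-bromo-2-methylpropanoate | BrC[C@@H](C)C(=O)O/C=C/C(C)=O
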